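Assumption: the SMILES is taken as the absolute configuration; locants C1–C20 follow the bicyclo[8.4.0]tetradecane core (C1/C10 ring-fusion CH, C2–O–C9 ether bridge, C3 quaternary C–O, C6 OMe, C7 Me, C11 OAc, C12 Me, C14–C15(Me)–C16H2–O–C3), which gives 1S,2S,3S,6R,7R,9S,10R,11R,12R,14S,15R.
Abbreviation: Hep = (2S,4R,5R)-1-(benzyloxy)-5-methoxy-4-methylhept-6-en-2-yl. Oxonane compounds 23–32 keep one set of ring locants (O1, C2 … C9 = core C2 … C9).

## Retrosynthetic overview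

1. 43 ⇐ acetylation and C11 oxidation/reduction ⇐ convex-face hydroboration of tetracyclic alkene 38 (sets C12); oxepane ⇐ triflate etherification of C16–OH by C3–OH after hydroboration of a C14 isopropenyl group (sets C15).
2. Cyclohexene and tetrahydrofuran rings ⇐ one intramolecular Diels–Alder reaction of tetraene 32 (diene on C9, enone on C2) across a preformed oxonane (sets C1, C10, C14).
3. Nine-membered oxonane ⇐ ring-closing metathesis at C4=C5 of ether-linked diene 22, then hydrogenation; C3 ⇐ chelation-controlled vinyl addition to methyl ketone 21.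
4. Key C–C bond C2–C3 ⇐ intermolecular Evans glycolate aldol of imide 15 with acetaldehyde 16 (sets C2); the C5–C10 part of 15 ⇐ intermolecular Evans propionate aldol with acrolein (C6, C7) plus (S)-benzyl glycidyl ether (C9).
5. Ring order: oxonane → tetrahydrofuran + cyclohexene (together) → oxepane.

## Route

Step 1
Reactants: 1 (S)-4-benzyl-3-propionyloxazolidin-2-one; 2 acrolein
Product: 4 (S)-4-benzyl-3-[(2S,3R)-3-hydroxy-2-methylpent-4-enoyl]oxazolidin-2-one, via dibutylboron Z-enolate 3 (not isolated)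
Conditions: Bu2BOTf, i-Pr2NEt, CH2Cl2, 0 °C; 2, −78 → 0 °C; pH 7 buffer, MeOH, H2O2
Reagents that add atoms: none
Why: Evans syn-aldol through the boron Z-enolate and a Zimmerman–Traxler chair in which the (S)-benzyl auxiliary blocks one enolate face, setting C7 and C6 together.

Step 2
Reactants: 4
Product: 5 (S)-4-benzyl-3-[(2S,3R)-3-methoxy-2-methylpent-4-enoyl]oxazolidin-2-one
Conditions: Me3OBF4, 1,8-bis(dimethylamino)naphthalene, CH2Cl2, rt
Reagents that add atoms: trimethyloxonium tetrafluoroborate, C[O+](C)C.F[B-](F)(F)F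
Why: O-methylation with an oxonium salt and a non-nucleophilic base avoids retro-aldol and epimerisation of the β-hydroxy imide.

Step 3
Reactants: 5
Product: 6 (2R,3R)-3-methoxy-2-methylpent-4-en-1-ol
Conditions: LiBH4, MeOH, Et2O, 0 °C
Reagents that add atoms: none
Why: Reductive cleavage of the N-acyloxazolidinone gives the primary alcohol and returns the auxiliary without touching a stereocentre.

Step 4
Reactants: 6
Product: 7 (3R,4S)-5-bromo-3-methoxy-4-methylpent-1-ene
Conditions: CBr4, PPh3, CH2Cl2, 0 °C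
Reagents that add atoms: carbon tetrabromide, BrC(Br)(Br)Br
Why: Appel bromination of the primary alcohol under neutral conditions leaves both stereocentres untouched.

Step 5
Reactants: 7; 8 (S)-benzyl glycidyl ether
Product: 10 (2S,4R,5R)-1-(benzyloxy)-5-methoxy-4-methylhept-6-en-2-ol, via Grignard reagent 9 (not isolated)
Conditions: Mg, THF, 40 °C; then CuI (10 mol %), 8, −30 → 0 °C
Reagents that add atoms: none
Why: Copper-catalysed SN2 opening of the epoxide at its terminal carbon by the Grignard reagent forms C8–C9, and C9 comes unchanged from the chiral epoxide.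

Step 6
Reactants: 10; 11 bromoacetic acid
Product: 12 (HepO)acetic acid
Conditions: NaH, THF/DMF, 0 °C → rt; then aqueous HCl
Reagents that add atoms: none
Why: Williamson etherification of the sodium alkoxide with sodium bromoacetate places the future C1–C2 unit on the C9 oxygen.

Step 7
Reactants: 12; 13 (R)-4-benzyloxazolidin-2-one
Product: 15 (R)-4-benzyl-3-[(HepO)acetyl]oxazolidin-2-one, via pivalic mixed anhydride 14 (not isolated)
Conditions: t-BuCOCl, Et3N, THF, −20 °C; then LiCl, 13, rt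
Reagents that add atoms: none
Why: N-acylation of the oxazolidinone through the mixed anhydride gives the glycolyl imide needed for auxiliary-controlled enolate chemistry.

Step 8 (key step)
Reactants: 15; 16 acetaldehyde
Product: 18 (R)-4-benzyl-3-[(2R,3S)-2-(HepO)-3-hydroxybutanoyl]oxazolidin-2-one, via dibutylboron Z-enolate 17 (not isolated)
Conditions: Bu2BOTf, Et3N, CH2Cl2, −78 → 0 °C; 16, −78 → 0 °C; pH 7 buffer, MeOH, H2O2
Reagents that add atoms: none
Why: Intermolecular Evans syn-glycolate aldol in which the (R)-auxiliary directs the aldehyde to one face of the boron Z-enolate, forming C2–C3 and setting C2 (the C3 carbinol is oxidised in step 11).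

Step 9
Reactants: 18
Product: 19 (2S,3S)-2-(HepO)butane-1,3-diol
Conditions: LiBH4, MeOH, THF, 0 °C
Reagents that add atoms: none
Why: Reductive removal of the auxiliary turns the acyl carbon into the C1 primary alcohol.

Step 10
Reactants: 19
Product: 20 (2S,3S)-3-(HepO)-4-[(tert-butyldimethylsilyl)oxy]butan-2-ol
Conditions: TBSCl, imidazole, CH2Cl2, −10 °C
Reagents that add atoms: tert-butyldimethylsilyl chloride, CC(C)(C)[Si](C)(C)Cl
Why: Silylation is selective for the primary over the secondary hydroxyl on steric grounds and gives a non-chelating C1 ether.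

Step 11
Reactants: 20
Product: 21 (S)-3-(HepO)-4-[(tert-butyldimethylsilyl)oxy]butan-2-one
Conditions: Dess–Martin periodinane, NaHCO3, CH2Cl2, rt
Reagents that add atoms: none
Why: Dess–Martin oxidation gives the α-alkoxy methyl ketone under buffered conditions that do not epimerise C2.

Step 12
Reactants: 21
Product: 22 (3S,4S)-4-(HepO)-5-[(tert-butyldimethylsilyl)oxy]-3-methylpent-1-en-3-ol
Conditions: CH2=CHMgBr, THF, −78 °C
Reagents that add atoms: vinylmagnesium bromide, C=C[Mg]Br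
Why: Cram-chelate Grignard addition in which Mg bridges the ketone and the α-ether oxygen, so vinyl attacks anti to the CH2OTBS group and sets the C3 tertiary carbinol.

Step 13
Reactants: 22
Product: 23 (2S,3S,4Z,6S,7R,9S)-9-[(benzyloxy)methyl]-2-{[(tert-butyldimethylsilyl)oxy]methyl}-6-methoxy-3,7-dimethyl-2,3,6,7,8,9-hexahydrooxonin-3-ol
Conditions: second-generation Grubbs catalyst (H2IMes)(PCy3)Cl2Ru=CHPh (10 mol %), CH2Cl2 (1 mM), 40 °C
Reagents that add atoms: none
Why: Ring-closing olefin metathesis of the two vinyl groups, helped by the gauche C–O bonds flanking the ether and the free allylic hydroxyl, closes the nine-membered ring at C4=C5 without touching a stereocentre.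

Step 14
Reactants: 23
Product: 24 (2S,3S,6R,7R,9S)-9-[(benzyloxy)methyl]-2-{[(tert-butyldimethylsilyl)oxy]methyl}-6-methoxy-3,7-dimethyloxonan-3-ol
Conditions: H2 (1 atm), [Ir(cod)(PCy3)(py)]PF6 (5 mol %), CH2Cl2, rt
Reagents that add atoms: none
Why: Hydroxyl-directed homogeneous hydrogenation saturates the ring alkene without hydrogenolysis of the allylic C–O bonds or the benzyl ether, and creates no stereocentre.

Step 15
Reactants: 24
Product: 25 (2S,3S,6R,7R,9S)-9-[(benzyloxy)methyl]-2-{[(tert-butyldimethylsilyl)oxy]methyl}-6-methoxy-3,7-dimethyl-3-[(triethylsilyl)oxy]oxonane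
Conditions: Et3SiOTf, 2,6-lutidine, CH2Cl2, −78 → 0 °C
Reagents that add atoms: triethylsilyl trifluoromethanesulfonate, CC[Si](CC)(CC)OS(=O)(=O)C(F)(F)F
Why: Silylation with the silyl triflate masks the tertiary hydroxyl so that it cannot add to the C10 aldehyde or enone made next.

Step 16
Reactants: 25
Product: 26 (2S,3S,6R,7R,9S)-2-{[(tert-butyldimethylsilyl)oxy]methyl}-9-(hydroxymethyl)-6-methoxy-3,7-dimethyl-3-[(triethylsilyl)oxy]oxonane
Conditions: H2 (1 atm), Pd(OH)2 on carbon, EtOAc, rt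
Reagents that add atoms: none
Why: Hydrogenolysis removes the benzyl ether in a neutral solvent in which both silyl ethers survive.

Step 17
Reactants: 26
Product: 27 (2S,3S,6R,7R,9S)-2-{[(tert-butyldimethylsilyl)oxy]methyl}-9-formyl-6-methoxy-3,7-dimethyl-3-[(triethylsilyl)oxy]oxonane
Conditions: Dess–Martin periodinane, NaHCO3, CH2Cl2, rt
Reagents that add atoms: none
Why: Dess–Martin oxidation gives the α-alkoxy aldehyde without epimerising C9.

Step 18
Reactants: 27
Product: 28 (2S,3S,6R,7R,9S)-2-{[(tert-butyldimethylsilyl)oxy]methyl}-6-methoxy-3,7-dimethyl-9-[(E)-3-oxobut-1-en-1-yl]-3-[(triethylsilyl)oxy]oxonane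
Conditions: Ph3P=CHC(O)CH3, toluene, 80 °C
Reagents that add atoms: 1-(triphenylphosphoranylidene)propan-2-one, CC(=O)C=P(c1ccccc1)(c1ccccc1)c1ccccc1
Why: Wittig olefination with the stabilised ylide gives the E-enone (C10=C11).

Step 19
Reactants: 28
Product: 29 (2S,3S,6R,7R,9S)-2-{[(tert-butyldimethylsilyl)oxy]methyl}-6-methoxy-3,7-dimethyl-9-[(E)-3-methylbuta-1,3-dien-1-yl]-3-[(triethylsilyl)oxy]oxonane
Conditions: Ph3PCH3Br, KOtBu, THF, 0 °C → rt
Reagents that add atoms: methyltriphenylphosphonium bromide, C[P+](c1ccccc1)(c1ccccc1)c1ccccc1.[Br-]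
Why: Wittig methylenation of the enone carbonyl gives the E-diene C10=C11–C12(Me)=C13.

Step 20
Reactants: 29
Product: 30 (2S,3S,6R,7R,9S)-2-(hydroxymethyl)-6-methoxy-3,7-dimethyl-9-[(E)-3-methylbuta-1,3-dien-1-yl]oxonan-3-ol
Conditions: Bu4NF, THF, rt
Reagents that add atoms: none
Why: Fluoride desilylation removes both silyl ethers now that the Michael-acceptor stage on the C9 side is past.

Step 21
Reactants: 30
Product: 31 (2R,3S,6R,7R,9S)-2-formyl-6-methoxy-3,7-dimethyl-9-[(E)-3-methylbuta-1,3-dien-1-yl]oxonan-3-ol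
Conditions: Dess–Martin periodinane, NaHCO3, CH2Cl2, 0 °C
Reagents that add atoms: none
Why: Dess–Martin oxidation touches only the primary alcohol because the tertiary one cannot be oxidised.

Step 22
Reactants: 31
Product: 33 (1R,2S,3S,6R,7R,9S,10R,14R)-14-acetyl-6-methoxy-3,7,12-trimethyl-2,9-epoxybicyclo[8.4.0]tetradec-11-en-3-ol, via tetraene enone 32 (not isolated)
Conditions: Ph3P=CHC(O)CH3, CH2Cl2, rt; then toluene, 80 °C
Reagents that add atoms: 1-(triphenylphosphoranylidene)propan-2-one, CC(=O)C=P(c1ccccc1)(c1ccccc1)c1ccccc1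
Why: Wittig olefination gives the E-enone, which undergoes a thermal intramolecular Diels–Alder reaction through the carbonyl-exo transition state on the diene face turned away from the oxonane, giving the cis ring fusion with H1 trans to H2 and to H14 (C1, C10, C14).

Step 23
Reactants: 33
Product: 34 (1S,2S,3S,6R,7R,9S,10R,14R)-6-methoxy-3,7,12-trimethyl-14-(prop-1-en-2-yl)-2,9-epoxybicyclo[8.4.0]tetradec-11-en-3-ol
Conditions: Ph3PCH3Br, KOtBu, THF, 0 → 40 °C
Reagents that add atoms: methyltriphenylphosphonium bromide, C[P+](c1ccccc1)(c1ccccc1)c1ccccc1.[Br-]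
Why: Wittig methylenation converts the acetyl group into the isopropenyl group, and C14 is safe because the equatorial arrangement present is the more stable one.

Step 24
Reactants: 34
Product: 36 (1S,2S,3S,6R,7R,9S,10R,14S)-14-[(2R)-1-hydroxypropan-2-yl]-6-methoxy-3,7,12-trimethyl-2,9-epoxybicyclo[8.4.0]tetradec-11-en-3-ol, via B-alkyl-9-BBN adduct 35 (not isolated)
Conditions: 9-BBN, THF, 0 °C → rt; then NaOH, H2O2, 0 °C
Reagents that add atoms: hydrogen peroxide, OO
Why: Hydroboration–oxidation with the bulky borane takes only the 1,1-disubstituted alkene and, in the conformer with H14 eclipsing C15=C16, attacks the face anti to C1, setting C15.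

Step 25
Reactants: 36
Product: 38 tetracyclic alkene (1S,2S,3S,6R,7R,9S,10R,14S,15R), i.e. 43 with a C11=C12 double bond and no C11 oxygen, via primary triflate 37 (not isolated)
Conditions: Tf2O, 2,6-lutidine, CH2Cl2, −78 → 0 °C
Reagents that add atoms: none
Why: Selective triflation of the primary alcohol is followed by intramolecular SN2 etherification by the C3 tertiary hydroxyl, which closes the oxepane without changing a stereocentre.

Step 26
Reactants: 38
Product: 40 (1S,2S,3S,6R,7R,9S,10S,11S,12R,14S,15R)-11-epi-alcohol (43 with an inverted, free C11 hydroxyl), via C11 alkylborane 39 (not isolated)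
Conditions: BH3·THF, THF, 0 °C → rt; then NaOH, H2O2
Reagents that add atoms: hydrogen peroxide, OO
Why: Hydroboration–oxidation adds H–B syn from the convex face opposite the cis-fused tetrahydrofuran ring, with boron on C11 and hydrogen on C12, which sets C12 and leaves C11 to be inverted.

Step 27
Reactants: 40
Product: 41 (1S,2S,3S,6R,7R,9S,10R,12R,14S,15R)-11-ketone
Conditions: Dess–Martin periodinane, NaHCO3, CH2Cl2, 0 °C
Reagents that add atoms: none
Why: Buffered Dess–Martin oxidation gives the ketone without epimerising the axial C12 methyl group.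

Step 28
Reactants: 41
Product: 42 (1S,2S,3S,6R,7R,9S,10S,11R,12R,14S,15R)-11-alcohol (deacetyl 43)
Conditions: NaBH4, CeCl3·7H2O, MeOH, −78 °C
Reagents that add atoms: none
Why: Luche-type hydride reduction proceeds by axial attack from the convex face, away from the axial C9 and C12-methyl substituents, giving the equatorial 11R alcohol under non-epimerising conditions.

Step 29
Reactants: 42
Product: 43 CNP0289153.2 (target)
Conditions: Ac2O, Et3N, DMAP (cat.), CH2Cl2, rt
Reagents that add atoms: acetic anhydride, CC(=O)OC(C)=O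
Why: DMAP-catalysed acetylation of the only free hydroxyl gives the target.

## Compound list

1 | (S)-4-benzyl-3-propionyloxazolidin-2-one | CCC(=O)N1C(=O)OC[C@@H]1Cc1ccccc1 | starting material
2 | acrolein | C=CC=O | starting material
3 | dibutylboron (Z)-enolate of 1 | C/C=C(\OB(CCCC)CCCC)N1C(=O)OC[C@@H]1Cc1ccccc1 | intermediate
4 | (S)-4-benzyl-3-[(2S,3R)-3-hydroxy-2-methylpent-4-enoyl]oxazolidin-2-one | C=C[C@@H](O)[C@H](C)C(=O)N1C(=O)OC[C@@H]1Cc1ccccc1 | intermediate
5 | (S)-4-benzyl-3-[(2S,3R)-3-methoxy-2-methylpent-4-enoyl]oxazolidin-2-one | C=C[C@@H](OC)[C@H](C)C(=O)N1C(=O)OC[C@@H]1Cc1ccccc1 | intermediate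
6 | (2R,3R)-3-methoxy-2-methylpent-4-en-1-ol | C=C[C@@H](OC)[C@H](C)CO | intermediate
7 | (3R,4S)-5-bromo-3-methoxy-4-methylpent-1-ene | C=C[C@@H](OC)[C@H](C)CBr | intermediate
8 | (S)-benzyl glycidyl ether, (S)-2-[(benzyloxy)methyl]oxirane | C1O[C@@H]1COCc1ccccc1 | starting material
9 | [(2S,3R)-3-methoxy-2-methylpent-4-en-1-yl]magnesium bromide | C=C[C@@H](OC)[C@H](C)C[Mg]Br | intermediate
10 | (2S,4R,5R)-1-(benzyloxy)-5-methoxy-4-methylhept-6-en-2-ol | C=C[C@@H](OC)[C@H](C)C[C@H](O)COCc1ccccc1 | intermediate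
11 | bromoacetic acid | OC(=O)CBr | starting material
12 | (HepO)acetic acid | C=C[C@@H](OC)[C@H](C)C[C@H](OCC(=O)O)COCc1ccccc1 | intermediate
13 | (R)-4-benzyloxazolidin-2-one | O=C1OC[C@@H](Cc2ccccc2)N1 | starting material
14 | mixed anhydride of 12 with pivalic acid | C=C[C@@H](OC)[C@H](C)C[C@H](OCC(=O)OC(=O)C(C)(C)C)COCc1ccccc1 | intermediate
15 | (R)-4-benzyl-3-[(HepO)acetyl]oxazolidin-2-one | C=C[C@@H](OC)[C@H](C)C[C@H](OCC(=O)N1C(=O)OC[C@H]1Cc1ccccc1)COCc1ccccc1 | intermediate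
16 | acetaldehyde | CC=O | starting material
17 | dibutylboron (Z)-enolate of 15 | C=C[C@@H](OC)[C@H](C)C[C@H](O/C=C(\OB(CCCC)CCCC)N1C(=O)OC[C@H]1Cc1ccccc1)COCc1ccccc1 | intermediate
18 | (R)-4-benzyl-3-[(2R,3S)-2-(HepO)-3-hydroxybutanoyl]oxazolidin-2-one | C=C[C@@H](OC)[C@H](C)C[C@H](O[C@H]([C@H](C)O)C(=O)N1C(=O)OC[C@H]1Cc1ccccc1)COCc1ccccc1 | intermediate
19 | (2S,3S)-2-(HepO)butane-1,3-diol | C=C[C@@H](OC)[C@H](C)C[C@H](O[C@H]([C@H](C)O)CO)COCc1ccccc1 | intermediate
20 | (2S,3S)-3-(HepO)-4-[(tert-butyldimethylsilyl)oxy]butan-2-ol | C=C[C@@H](OC)[C@H](C)C[C@H](O[C@H]([C@H](C)O)CO[Si](C)(C)C(C)(C)C)COCc1ccccc1 | intermediate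
21 | (S)-3-(HepO)-4-[(tert-butyldimethylsilyl)oxy]butan-2-one | C=C[C@@H](OC)[C@H](C)C[C@H](O[C@H](C(C)=O)CO[Si](C)(C)C(C)(C)C)COCc1ccccc1 | intermediate
22 | (3S,4S)-4-(HepO)-5-[(tert-butyldimethylsilyl)oxy]-3-methylpent-1-en-3-ol | C=C[C@@H](OC)[C@H](C)C[C@H](O[C@H]([C@@](C)(O)C=C)CO[Si](C)(C)C(C)(C)C)COCc1ccccc1 | intermediate
23 | (2S,3S,4Z,6S,7R,9S)-9-[(benzyloxy)methyl]-2-{[(tert-butyldimethylsilyl)oxy]methyl}-6-methoxy-3,7-dimethyl-2,3,6,7,8,9-hexahydrooxonin-3-ol | CO[C@@H]1/C=C\[C@](C)(O)[C@H](CO[Si](C)(C)C(C)(C)C)O[C@H](COCc2ccccc2)C[C@H]1C | intermediate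
24 | (2S,3S,6R,7R,9S)-9-[(benzyloxy)methyl]-2-{[(tert-butyldimethylsilyl)oxy]methyl}-6-methoxy-3,7-dimethyloxonan-3-ol | CO[C@@H]1CC[C@](C)(O)[C@H](CO[Si](C)(C)C(C)(C)C)O[C@H](COCc2ccccc2)C[C@H]1C | intermediate
25 | 3-O-triethylsilyl ether of 24 | CO[C@@H]1CC[C@](C)(O[Si](CC)(CC)CC)[C@H](CO[Si](C)(C)C(C)(C)C)O[C@H](COCc2ccccc2)C[C@H]1C | intermediate
26 | (2S,3S,6R,7R,9S)-2-{[(tert-butyldimethylsilyl)oxy]methyl}-9-(hydroxymethyl)-6-methoxy-3,7-dimethyl-3-[(triethylsilyl)oxy]oxonane | CO[C@@H]1CC[C@](C)(O[Si](CC)(CC)CC)[C@H](CO[Si](C)(C)C(C)(C)C)O[C@H](CO)C[C@H]1C | intermediate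
27 | (2S,3S,6R,7R,9S)-2-{[(tert-butyldimethylsilyl)oxy]methyl}-9-formyl-6-methoxy-3,7-dimethyl-3-[(triethylsilyl)oxy]oxonane | CO[C@@H]1CC[C@](C)(O[Si](CC)(CC)CC)[C@H](CO[Si](C)(C)C(C)(C)C)O[C@H](C=O)C[C@H]1C | intermediate
28 | (2S,3S,6R,7R,9S)-2-{[(tert-butyldimethylsilyl)oxy]methyl}-6-methoxy-3,7-dimethyl-9-[(E)-3-oxobut-1-en-1-yl]-3-[(triethylsilyl)oxy]oxonane | CO[C@@H]1CC[C@](C)(O[Si](CC)(CC)CC)[C@H](CO[Si](C)(C)C(C)(C)C)O[C@H](/C=C/C(C)=O)C[C@H]1C | intermediate
29 | (2S,3S,6R,7R,9S)-2-{[(tert-butyldimethylsilyl)oxy]methyl}-6-methoxy-3,7-dimethyl-9-[(E)-3-methylbuta-1,3-dien-1-yl]-3-[(triethylsilyl)oxy]oxonane | CO[C@@H]1CC[C@](C)(O[Si](CC)(CC)CC)[C@H](CO[Si](C)(C)C(C)(C)C)O[C@H](/C=C/C(C)=C)C[C@H]1C | intermediate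
30 | (2S,3S,6R,7R,9S)-2-(hydroxymethyl)-6-methoxy-3,7-dimethyl-9-[(E)-3-methylbuta-1,3-dien-1-yl]oxonan-3-ol | CO[C@@H]1CC[C@](C)(O)[C@H](CO)O[C@H](/C=C/C(C)=C)C[C@H]1C | intermediate
31 | (2R,3S,6R,7R,9S)-2-formyl-6-methoxy-3,7-dimethyl-9-[(E)-3-methylbuta-1,3-dien-1-yl]oxonan-3-ol | CO[C@@H]1CC[C@](C)(O)[C@H](C=O)O[C@H](/C=C/C(C)=C)C[C@H]1C | intermediate
32 | (2S,3S,6R,7R,9S)-6-methoxy-3,7-dimethyl-9-[(E)-3-methylbuta-1,3-dien-1-yl]-2-[(E)-3-oxobut-1-en-1-yl]oxonan-3-ol | CO[C@@H]1CC[C@](C)(O)[C@H](/C=C/C(C)=O)O[C@H](/C=C/C(C)=C)C[C@H]1C | intermediate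
33 | (1R,2S,3S,6R,7R,9S,10R,14R)-14-acetyl-6-methoxy-3,7,12-trimethyl-2,9-epoxybicyclo[8.4.0]tetradec-11-en-3-ol | CO[C@@H]1CC[C@](C)(O)[C@H]2O[C@@H](C[C@H]1C)[C@@H]3C=C(C)C[C@@H](C(C)=O)[C@H]23 | intermediate
34 | (1S,2S,3S,6R,7R,9S,10R,14R)-6-methoxy-3,7,12-trimethyl-14-(prop-1-en-2-yl)-2,9-epoxybicyclo[8.4.0]tetradec-11-en-3-ol | CO[C@@H]1CC[C@](C)(O)[C@H]2O[C@@H](C[C@H]1C)[C@@H]3C=C(C)C[C@@H](C(C)=C)[C@H]23 | intermediate
35 | C16 B-alkyl-9-borabicyclo[3.3.1]nonane adduct of 34 | CO[C@@H]1CC[C@](C)(O)[C@H]2O[C@@H](C[C@H]1C)[C@@H]3C=C(C)C[C@@H]([C@@H](C)CB4C5CCCC4CCC5)[C@H]23 | intermediate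
36 | (1S,2S,3S,6R,7R,9S,10R,14S)-14-[(2R)-1-hydroxypropan-2-yl]-6-methoxy-3,7,12-trimethyl-2,9-epoxybicyclo[8.4.0]tetradec-11-en-3-ol | CO[C@@H]1CC[C@](C)(O)[C@H]2O[C@@H](C[C@H]1C)[C@@H]3C=C(C)C[C@@H]([C@@H](C)CO)[C@H]23 | intermediate
37 | C16 trifluoromethanesulfonate of 36 | CO[C@@H]1CC[C@](C)(O)[C@H]2O[C@@H](C[C@H]1C)[C@@H]3C=C(C)C[C@@H]([C@@H](C)COS(=O)(=O)C(F)(F)F)[C@H]23 | intermediate
38 | tetracyclic alkene (1S,2S,3S,6R,7R,9S,10R,14S,15R): 43 with C11=C12 double bond and no C11 oxygen | CO[C@@H]1CC[C@]2(C)OC[C@H](C)[C@@H]3CC(C)=C[C@@H]4[C@H]3[C@@H]2O[C@H]4C[C@H]1C | intermediate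
39 | C11 alkylborane from 38 (boron on C11, H on C12, both on the convex face) | CO[C@@H]1CC[C@]2(C)OC[C@H](C)[C@@H]3C[C@@H](C)[C@H](B)[C@@H]4[C@H]3[C@@H]2O[C@H]4C[C@H]1C | intermediate
40 | (1S,2S,3S,6R,7R,9S,10S,11S,12R,14S,15R)-11-epi-alcohol | CO[C@@H]1CC[C@]2(C)OC[C@H](C)[C@@H]3C[C@@H](C)[C@H](O)[C@@H]4[C@H]3[C@@H]2O[C@H]4C[C@H]1C | intermediate
41 | (1S,2S,3S,6R,7R,9S,10R,12R,14S,15R)-11-ketone | CO[C@@H]1CC[C@]2(C)OC[C@H](C)[C@@H]3C[C@@H](C)C(=O)[C@@H]4[C@H]3[C@@H]2O[C@H]4C[C@H]1C | intermediate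
42 | (1S,2S,3S,6R,7R,9S,10S,11R,12R,14S,15R)-11-alcohol (deacetyl 43) | CO[C@@H]1CC[C@]2(C)OC[C@H](C)[C@@H]3C[C@@H](C)[C@@H](O)[C@@H]4[C@H]3[C@@H]2O[C@H]4C[C@H]1C | intermediate
43 | CNP0289153.2, (1S,2S,3S,6R,7R,9S,10R,11R,12R,14S,15R)-11-acetate | CO[C@@H]1CC[C@]2(C)OC[C@H](C)[C@@H]3C[C@@H](C)[C@@H](OC(C)=O)[C@@H]4[C@H]3[C@@H]2O[C@H]4C[C@H]1C | target

## Totals and risks

Total step count: 29. Longest linear sequence: 29 steps (1 → 43).

The three steps most likely to fail: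

Step 13 (ring-closing metathesis). One alkene sits on the fully substituted C3, and a nine-membered ring invites oligomers. The fallback sets out from ketone 21. Chelation-controlled addition of (E)-hepta-1,6-dien-1-ylmagnesium bromide (from (E)-1-iodohepta-1,6-diene, t-BuLi, MgBr2·OEt2; THF, −78 °C) gives the relay tertiary alcohol F1. Relay ring-closing metathesis with the second-generation Hoveyda–Grubbs catalyst (H2IMes)Cl2Ru=CH(C6H4-2-OiPr) (CH2Cl2, 1 mM, 40 °C) loads the carbene at the unhindered chain end, expels cyclopentene to place it on C4, and closes onto the C5 vinyl group. This comes back to the route at oxonene 23.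

Step 22 (Wittig/Diels–Alder cascade). The facial and exo/endo selectivity is argued by analogy with unsaturated oxonenes, and the enone cyclises before it can be purified. The fallback sets out from aldehyde 31. Wittig olefination with methyl (triphenylphosphoranylidene)acetate gives the slower-reacting, isolable tetraene methyl ester F2. It is purified and cyclised separately (toluene, BHT, 110 °C) to the ester cycloadduct F3, whose diastereomers can be separated. MeNHOMe·HCl/i-PrMgCl gives the Weinreb amide F4, and MeMgBr returns to the route at methyl ketone 33.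

Step 24 (C15 by acyclic hydroboration). The selectivity depends on how well C1 and C13 are differentiated. The fallback sets out from aldehyde 31 and carries the C16 oxygen through the cycloaddition. Wittig reaction with 1-[(4-methoxybenzyl)oxy]-3-(triphenylphosphoranylidene)propan-2-one gives the tetraene enone F5, which cyclises as in step 22 to the PMB-oxymethyl ketone F6. Wittig methylenation gives the 1,1-disubstituted alkene F7, and DDQ frees the allylic alcohol F8. Tf2O/2,6-lutidine gives the allylic triflate F9, which the C3 hydroxyl traps to give the methylene-oxepane F10. Hydrogenation with RhCl(PPh3)3 (H2, benzene) then sets C15 inside the ring by adding to the exocyclic alkene from the face of H14 (anti to C13), leaving the trisubstituted C11=C12 alkene alone. This comes back to the route at tetracyclic alkene 38.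

## Further compounds

F1 | step 13 | (3S,4S,E)-4-(HepO)-5-[(tert-butyldimethylsilyl)oxy]-3-methylnona-1,8-dien-3-ol carrying the relay chain at C4 of the core (relay tertiary alcohol) | C=C[C@@H](OC)[C@H](C)C[C@H](O[C@H]([C@@](C)(O)/C=C/CCCC=C)CO[Si](C)(C)C(C)(C)C)COCc1ccccc1
F2 | step 22 | tetraene methyl ester: 32 with CO2Me in place of the acetyl group | CO[C@@H]1CC[C@](C)(O)[C@H](/C=C/C(=O)OC)O[C@H](/C=C/C(C)=C)C[C@H]1C
F3 | step 22 | ester cycloadduct: 33 with CO2Me at C14 in place of acetyl | CO[C@@H]1CC[C@](C)(O)[C@H]2O[C@@H](C[C@H]1C)[C@@H]3C=C(C)C[C@@H](C(=O)OC)[C@H]23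
F4 | step 22 | Weinreb amide: 33 with C(=O)N(Me)OMe at C14 in place of acetyl | CO[C@@H]1CC[C@](C)(O)[C@H]2O[C@@H](C[C@H]1C)[C@@H]3C=C(C)C[C@@H](C(=O)N(C)OC)[C@H]23
F5 | step 24 | tetraene enone: 32 with a (4-methoxybenzyl)oxymethyl ketone in place of the methyl ketone | CO[C@@H]1CC[C@](C)(O)[C@H](/C=C/C(=O)COCc2ccc(OC)cc2)O[C@H](/C=C/C(C)=C)C[C@H]1C
F6 | step 24 | cycloadduct: 33 with C(=O)CH2OPMB at C14 | CO[C@@H]1CC[C@](C)(O)[C@H]2O[C@@H](C[C@H]1C)[C@@H]3C=C(C)C[C@@H](C(=O)COCc4ccc(OC)cc4)[C@H]23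
F7 | step 24 | 1,1-disubstituted alkene: 34 with CH2OPMB in place of the isopropenyl methyl group | CO[C@@H]1CC[C@](C)(O)[C@H]2O[C@@H](C[C@H]1C)[C@@H]3C=C(C)C[C@@H](C(=C)COCc4ccc(OC)cc4)[C@H]23
F8 | step 24 | allylic alcohol: 34 with CH2OH in place of the isopropenyl methyl group | CO[C@@H]1CC[C@](C)(O)[C@H]2O[C@@H](C[C@H]1C)[C@@H]3C=C(C)C[C@@H](C(=C)CO)[C@H]23
F9 | step 24 | allylic triflate of F8 | CO[C@@H]1CC[C@](C)(O)[C@H]2O[C@@H](C[C@H]1C)[C@@H]3C=C(C)C[C@@H](C(=C)COS(=O)(=O)C(F)(F)F)[C@H]23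
F10 | step 24 | methylene-oxepane: 38 with an exocyclic C15=CH2 in place of C15H(CH3) | CO[C@@H]1CC[C@]2(C)OCC(=C)[C@@H]3CC(C)=C[C@@H]4[C@H]3[C@@H]2O[C@H]4C[C@H]1C
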